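The data are simulated from invented constants; the scatter is artificial.

The reading at 15 min comes after a countable number of target lifetimes, and the share asked for can be reckoned from that count.

| flask | starting material | temperature | remark | time |
|---|---|---|---|---|
| Tuesday's | 0.070 M | 45 °C | run made earlier |  |
| Sunday's | 0.11 M | 65 °C | run made earlier |  |
| ash | 0.050 M | 65 °C |  | 15 min |
| oak | 0.050 M | 50 °C |  | 15 min |
| elm | 0.050 M |  | at 50 °C until 10 min, from then on at 80 °C | 15 min |
| alder | 0.050 M | 80 °C |  | 15 min |

| run | time / min | target / % | isomer of the product / % | side product / % |
|---|---|---|---|---|
| Tuesday's | 10.0 | 1.0 | 0.6 | 0.1 |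
| Tuesday's | 20.0 | 1.4 | 1.1 | 0.9 |
| Tuesday's | 30.0 | 1.6 | 2.9 | 1.9 |
| Tuesday's | 40.0 | 2.0 | 2.9 | 2.8 |
| Sunday's | 1.33 | 1.6 | 1.2 | 0.8 |
| Sunday's | 3.00 | 2.9 | 2.8 | 2.5 |
| Sunday's | 6.00 | 3.8 | 4.8 | 4.0 |
| Sunday's | 15.0 | 6.4 | 11.7 | 12.9 |

(scatter of a reading: 0.5 percentage points)

* the flask with the highest share of target in all that became target or isomer of the product or side product ("all alike" if they lie within 1.5 percentage points) (ash / oak / elm / alder / all alike)
* share of target in all that became target or isomer of the product or side product, ash
* share of target in all that became target or isomer of the product or side product, oak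
* share of target in all that became target or isomer of the product or side product, elm
* share of target in all that became target or isomer of the product or side product, alder

- percentages count the starting material that a species holds: one homo dimer or side product counts as two
- candidate steps: starting material <-> other conformer; starting material -> target; other conformer -> isomer of the product; 2 starting material -> homo dimer; starting material + target -> side product
- in a conversion other conformer counts as not yet reacted

1. Bench rule: while [starting material] stays near its charge, target falls pseudo-first-order to side product with lifetime τ = 1/(k[starting material]). Target made steadily has stood on average at half its final amount, and each side product counts as two, so [side product]/[target] ≈ N = t/τ.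

2. Sunday's run shares the temperature and time of ash, so its last ratio, 2.02 at 0.11 M, scales to the 0.050 M of ash: the target lifetime against side product in ash is 16.4 min, so N = 0.916.

3. Sunday's last reading gives isomer of the product over target made (target plus half the side product) as ρ = 0.911. The share is then 1/(1 + ρ(1 + N/2) + N), which for ash gives 30.8%.

4. The last readings give k = 0.500 /M/min on Tuesday's run and 1.22 /M/min on Sunday's. Interpolating ln k in temperature gives oak N = 0.469 and a share of 38.6%.

5. The border: the rule needs starting material to outlast the reading. Read products appear at 0.00192 /min on Tuesday's run and 0.0207 /min on Sunday's, which extrapolates to a read-product time at 80 °C of 8.16 min; homo dimer goes unread, so this time covers the read routes and is no lifetime of starting material. Alder's 15 min is 1.84 such times, past the border, so as an estimate its count is cut at that time: with k = 2.39 /M/min, N = 0.974 and the share is 30.1%.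

6. In elm the 10 min at 50 °C equal 0.284 min of hot making, so the count runs over the hot stage, which is shorter than the read-product time: taken as an estimate with [starting material] at its charge, N = 0.597 and the share in elm is 36.0%, behind oak.

The forecast, higher than this reckoning in each flask, gives 34.5% for ash, 41.3% for oak, 40.9% for elm and 34.1% for alder, names oak, and judges: “Oak and elm are nearly tied; oak has a slight edge.”

The flasks give 29.5% for ash, 41.1% for oak, 35.2% for elm and 29.8% for alder, with oak highest.

    starting material ⇌ other conformer (K = 0.500, k = 0.0792 /min, Ea = 117 kJ/mol, ΔH = 24.0 kJ/mol)
    starting material → target (k = 0.0856 /min, Ea = 117 kJ/mol)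
    other conformer → isomer of the product (k = 3.68 /min, Ea = 80.0 kJ/mol)
    2 starting material → homo dimer (k = 1.02 /M/min, Ea = 69.0 kJ/mol)
    starting material + target → side product (k = 4.43 /M/min, Ea = 57.0 kJ/mol)
    (constants at 80 °C)

Ash reads 10.1% side product against 9.44% target, a ratio of 1.07 beside the 0.916 lifetimes counted from 16.4 min. Oak stands highest because its 15 min is a short time for that flask: left ten times as long, oak falls from 41.1% to 14.6%. A neighbour of ash charged with 0.013 M stretches the lifetime to 63.1 min, so its 15 min counts 0.238 lifetimes; that neighbour reads a ratio of 0.293 and a share of 44.0%.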